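**Retrosynthetic overview**

1. The target is disconnected to a furan-fused cyclononene bearing a furylic acetate: a redox-neutral, dearomatising 1,3-transposition (furylic ionisation, water capture at the furan α-carbon, ring opening) would unveil the C6=C7 enal and both formyl groups at once.
2. The nine-membered ring comes from an acyclic diene by ring-closing metathesis, which forms the Z-trisubstituted C3=C4 alkene.
3. The diene comes from a 4-bromofuran-3-yl homoallylic alcohol by formylation, allylation and acetylation.
4. That alcohol comes from (R)-citronellal (supplies C-2′) and a furyl(mesityl)iodonium salt: enamine/copper α-arylation sets C-9, reagent-controlled methallylation sets C-1.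
5. Ring order: the furan ring is bought in (3,4-dibromofuran), the nine-membered carbocycle is closed in step 6, and the furan ring is opened in step 7.

Assumption: locants in the comments are those of the target name; the furylic carbinol/acetate carbon (future C-6) is carried as both configurations; the (2S,5S)-imidazolidinone is taken to shield the enamine face on the side of its benzyl group (if the sense proves opposite, its enantiomer is used).

**Route**

Step 1
Reactants: 1 3,4-dibromofuran
Product: 3 (4-bromofuran-3-yl)boronic acid, via (4-bromofuran-3-yl)lithium 2 (not isolated)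
Conditions: n-BuLi (1.05 equiv), Et2O, −78 °C; B(OiPr)3, −78 → 0 °C; 1 M HCl
Reagents that add atoms: n-butyllithium CCCC[Li] (lithium of 2); triisopropyl borate CC(C)OB(OC(C)C)OC(C)C (boron); water O (hydroxyl oxygens)
Why: One of the two equivalent C–Br bonds undergoes bromine–lithium exchange at −78 °C, where the 3-furyllithium neither loses LiBr nor migrates to the α-position, and electrophilic borylation followed by hydrolysis gives the boronic acid (halogen–metal exchange, borylation).

Step 2
Reactants: 3 (4-bromofuran-3-yl)boronic acid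
Product: 4 (4-bromofuran-3-yl)(2,4,6-trimethylphenyl)iodonium trifluoromethanesulfonate
Conditions: MesI(OAc)2 (1.0 equiv) premixed with TfOH (1.0 equiv), CH2Cl2, 0 °C; add 3 at −30 °C, then 23 °C; trituration with Et2O
Reagents that add atoms: (diacetoxyiodo)mesitylene CC(=O)OI(OC(C)=O)c1c(C)cc(C)cc1C; trifluoromethanesulfonic acid OS(=O)(=O)C(F)(F)F
Why: The electrophilic trivalent-iodine species MesI(OAc)(OTf) formed in the flask takes the furyl group from boron by ipso-substitution, which is faster than attack at the free furan α-positions, and the hindered mesityl group is the ligand that is not transferred in step 3 (diaryliodonium synthesis by boron-to-iodine transmetalation).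

Step 3
Reactants: 4 (4-bromofuran-3-yl)(2,4,6-trimethylphenyl)iodonium trifluoromethanesulfonate; 5 (R)-citronellal
Product: 7 (4R,5R,6R)-5-(4-bromofuran-3-yl)-2,6,10-trimethylundeca-1,9-dien-4-ol, via (2R,3R)-2-(4-bromofuran-3-yl)-3,7-dimethyloct-6-enal 6 (not isolated)
Conditions: CuBr (10 mol %), (2S,5S)-5-benzyl-2-tert-butyl-3-methylimidazolidin-4-one·Cl3CCO2H (10 mol %), NaHCO3, toluene/Et2O 2:1, 23 °C; filter under Ar; add to (+)-Ipc2B(2-methylallyl) [made from (+)-Ipc2BOMe (the (−)-α-pinene series) and 2-methylallylmagnesium chloride], Et2O, −78 °C; NaOH, H2O2, 0 → 23 °C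
Reagents that add atoms: (+)-B-(2-methylallyl)diisopinocampheylborane CC(=C)CB([C@H]1C[C@H]2C[C@@H]([C@@H]1C)C2(C)C)[C@H]1C[C@H]2C[C@@H]([C@@H]1C)C2(C)C (methallyl group, originally from 2-methylallylmagnesium chloride CC(=C)C[Mg]Cl)
Why: The imidazolidinone converts 5 into its E-enamine, which is arylated by the furyl–trivalent-copper species generated from CuBr and 4 on the face opposite the catalyst benzyl group, so the future C-9 is set R under catalyst control while C-2′ from citronellal is untouched (dual copper/enamine α-arylation of aldehydes), and the unpurified, epimerisable aldehyde 6 is trapped at −78 °C by the Brown methallylborane through a chair Zimmerman–Traxler transition state on its Re face, a choice reinforced by the Felkin–Anh preference (furyl as the large group), which sets the future C-1 as R.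

Step 4
Reactants: 7 (4R,5R,6R)-5-(4-bromofuran-3-yl)-2,6,10-trimethylundeca-1,9-dien-4-ol
Product: 9 4-[(4R,5R,6R)-4-hydroxy-2,6,10-trimethylundeca-1,9-dien-5-yl]furan-3-carbaldehyde (drawn in its open form), via dilithiated furyllithium alkoxide 8 (not isolated)
Conditions: t-BuLi (3.1 equiv), Et2O, −78 °C; DMF, −78 → 0 °C; H2O
Reagents that add atoms: tert-butyllithium CC(C)(C)[Li] (lithium of 8); N,N-dimethylformamide CN(C)C=O (formyl group)
Why: After deprotonation of the hydroxyl group, bromine–lithium exchange with t-BuLi at −78 °C outpaces any reaction with the isolated alkenes, and the resulting 3-furyllithium is formylated by DMF (Bouveault formylation) without touching the three stereocentres.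

Step 5
Reactants: 9 4-[(4R,5R,6R)-4-hydroxy-2,6,10-trimethylundeca-1,9-dien-5-yl]furan-3-carbaldehyde
Product: 11 (4R,5R,6R)-5-[4-(1-acetoxybut-3-en-1-yl)furan-3-yl]-2,6,10-trimethylundeca-1,9-dien-4-yl acetate (both configurations at the furylic carbon), via bis(bromomagnesium) dialkoxide 10 (not isolated)
Conditions: allylmagnesium bromide (3 equiv), THF, −78 → 0 °C; then Ac2O (6 equiv), DMAP (20 mol %), 0 → 23 °C
Reagents that add atoms: allylmagnesium bromide C=CC[Mg]Br; acetic anhydride CC(=O)OC(C)=O
Why: The Grignard reagent adds to the furan aldehyde to give the homoallylic alkoxide as a mixture at the new furylic carbon, which is acceptable because that carbon becomes sp2 in step 7, and acetic anhydride acylates both magnesium alkoxides in the same flask, installing the C-1 acetate of the target and the furylic leaving group (Grignard 1,2-addition, in situ O-acylation).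

Step 6
Reactants: 11 (4R,5R,6R)-5-[4-(1-acetoxybut-3-en-1-yl)furan-3-yl]-2,6,10-trimethylundeca-1,9-dien-4-yl acetate
Product: 12 (4R,5R,7Z)-7-methyl-4-[(2R)-6-methylhept-5-en-2-yl]-5,6,9,10-tetrahydro-4H-cyclonona[c]furan-5,10-diyl diacetate (both C-10 configurations)
Conditions: second-generation Hoveyda–Grubbs catalyst (10 mol %, two portions), 1,4-benzoquinone (20 mol %), toluene (1 mM), 80 °C, Ar sparge
Reagents that add atoms: none
Why: Ring-closing metathesis between the monosubstituted and the 1,1-disubstituted alkene, driven by loss of ethene at high dilution, closes the nine-membered carbocycle across the rigid, cis-disposed furan 3,4-positions, and the medium ring admits only the Z-trisubstituted C3=C4 alkene, while the more hindered prenyl-type alkene and the stereocentres stay intact.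

Step 7
Reactants: 12 (4R,5R,7Z)-7-methyl-4-[(2R)-6-methylhept-5-en-2-yl]-5,6,9,10-tetrahydro-4H-cyclonona[c]furan-5,10-diyl diacetate
Product: 13 (1R,3Z,6E,8R,9R)-7,8-diformyl-3-methyl-9-[(2R)-6-methylhept-5-en-2-yl]cyclonona-3,6-dien-1-yl acetate (CNP0113811.6)
Conditions: Sc(OTf)3 (10 mol %), MeCN/H2O 4:1, 23 → 45 °C; pH 7 buffer
Reagents that add atoms: water O
Why: Proposed new method: Sc(OTf)3 ionises the furylic acetate to a 3-furylmethyl cation whose oxocarbenium resonance form places the charge on the neighbouring furan α-carbon, water adds there to give a 2-hydroxy-3-alkylidene-2,3-dihydrofuran that ring-opens to the C-7 enal (C6=C7 formed ring-cis, hence 6E) and an enol that ketonises at C-8, this epimerisable centre settling trans to the C-9 side chain (8R), and carbinol formed by capture at the exocyclic carbon re-ionises under the same conditions whereas the dialdehyde does not; the closest known reaction types are the hydrative ring opening of 2-furylcarbinol cations at the remote α-carbon (first stage of the Piancatelli rearrangement) and α-substitution of 3-furylmethyl electrophiles.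

**Compound list**

1 | 3,4-dibromofuran | Brc1cocc1Br | starting material
2 | (4-bromofuran-3-yl)lithium | [Li]c1cocc1Br | intermediate
3 | (4-bromofuran-3-yl)boronic acid | OB(O)c1cocc1Br | intermediate
4 | (4-bromofuran-3-yl)(2,4,6-trimethylphenyl)iodonium trifluoromethanesulfonate | Cc1cc(C)c([I+]c2cocc2Br)c(C)c1.[O-]S(=O)(=O)C(F)(F)F | intermediate
5 | (R)-citronellal, (3R)-3,7-dimethyloct-6-enal | O=CC[C@H](C)CCC=C(C)C | starting material
6 | (2R,3R)-2-(4-bromofuran-3-yl)-3,7-dimethyloct-6-enal | O=C[C@@H](c1cocc1Br)[C@H](C)CCC=C(C)C | intermediate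
7 | (4R,5R,6R)-5-(4-bromofuran-3-yl)-2,6,10-trimethylundeca-1,9-dien-4-ol | O[C@H](CC(C)=C)[C@@H](c1cocc1Br)[C@H](C)CCC=C(C)C | intermediate
8 | lithium (4R,5R,6R)-5-(4-lithiofuran-3-yl)-2,6,10-trimethylundeca-1,9-dien-4-olate | [Li]O[C@H](CC(C)=C)[C@@H](c1cocc1[Li])[C@H](C)CCC=C(C)C | intermediate
9 | 4-[(4R,5R,6R)-4-hydroxy-2,6,10-trimethylundeca-1,9-dien-5-yl]furan-3-carbaldehyde | O[C@H](CC(C)=C)[C@@H](c1cocc1C=O)[C@H](C)CCC=C(C)C | intermediate
10 | bis(bromomagnesium) dialkoxide of (4R,5R,6R)-5-[4-(1-hydroxybut-3-en-1-yl)furan-3-yl]-2,6,10-trimethylundeca-1,9-dien-4-ol | Br[Mg]O[C@H](CC(C)=C)[C@@H](c1cocc1C(O[Mg]Br)CC=C)[C@H](C)CCC=C(C)C | intermediate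
11 | (4R,5R,6R)-5-[4-(1-acetoxybut-3-en-1-yl)furan-3-yl]-2,6,10-trimethylundeca-1,9-dien-4-yl acetate (both furylic configurations) | CC(=O)O[C@H](CC(C)=C)[C@@H](c1cocc1C(OC(C)=O)CC=C)[C@H](C)CCC=C(C)C | intermediate
12 | (4R,5R,7Z)-7-methyl-4-[(2R)-6-methylhept-5-en-2-yl]-5,6,9,10-tetrahydro-4H-cyclonona[c]furan-5,10-diyl diacetate (both C-10 configurations) | CC(=O)O[C@@H]1C/C(C)=C\CC(OC(C)=O)c2cocc2[C@H]1[C@H](C)CCC=C(C)C | intermediate
13 | (1R,3Z,6E,8R,9R)-7,8-diformyl-3-methyl-9-[(2R)-6-methylhept-5-en-2-yl]cyclonona-3,6-dien-1-yl acetate | CC(=O)O[C@@H]1C/C(C)=C\C/C=C(/C=O)[C@H](C=O)[C@H]1[C@H](C)CCC=C(C)C | target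

**Totals and risks**

Total step count: 7. Longest linear sequence: 7 steps (1 to 13); 5 enters in step 3.

Steps most likely to fail:

Step 7 (dearomative transposition). The isomerisation is estimated to be close to thermoneutral, so it relies on a kinetic funnel. The cation may be captured at the exocyclic carbon, lose a proton to give a dienylfuran, or give a C-8 epimer mixture. The fallback sets out from 12 and comes back at 13. Et3SiH with BF3·OEt2 (CH2Cl2, −78 °C) removes the furylic acetate and gives the deoxy furan (4R,5R,7Z)-7-methyl-4-[(2R)-6-methylhept-5-en-2-yl]-5,6,9,10-tetrahydro-4H-cyclonona[c]furan-5-yl acetate F6. Singlet oxygen (O2, tetraphenylporphyrin, light, CH2Cl2, −78 °C) reacts with the dialkylfuran far faster than with the trisubstituted alkenes and gives the furan 1,3-endoperoxide of that compound F7. Me2S in the same flask reduces it to the cis-enedial (1R,3Z,7Z,9R)-7,8-diformyl-3-methyl-9-[(2R)-6-methylhept-5-en-2-yl]cyclonona-3,7-dien-1-yl acetate F8. Catalytic DBU then shifts the double bond by γ-deprotonation at the less hindered C-6 and α-protonation at C-8 to give 13.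

Step 6 (nine-membered ring closure). Oligomerisation or ring closure onto the prenyl-type alkene may compete. The fallback sets out from 9 and comes back at 12. Allylmagnesium bromide with aqueous work-up gives the free diol (4R,5R,6R)-5-[4-(1-hydroxybut-3-en-1-yl)furan-3-yl]-2,6,10-trimethylundeca-1,9-dien-4-ol F3. Camphorsulfonic acid in CH2Cl2 over 4 Å sieves closes a furo[3,4-c]pyran by reversible furylic ionisation and gives the 4,6-cis ether (4S,6R,7R)-4-allyl-6-(2-methylallyl)-7-[(2R)-6-methylhept-5-en-2-yl]-6,7-dihydro-4H-furo[3,4-c]pyran F4. Second-generation Grubbs catalyst then has to close only a seven-membered oxacycle on this cis template and gives the oxygen-bridged cyclononene (4R,5R,7Z,10S)-5,10-epoxy-7-methyl-4-[(2R)-6-methylhept-5-en-2-yl]-5,6,9,10-tetrahydro-4H-cyclonona[c]furan F5. Ac2O with catalytic Sc(OTf)3 opens the furylic C–O bond acylatively and gives 12.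

Step 3 (α-arylation and its stereocontrol). A heteroaryl(mesityl)iodonium salt and a β-branched chiral aldehyde are both outside the usual scope, and the diastereomer ratio at the furyl-bearing carbon is not assured. The fallback sets out from 1 and 5 and comes back at 7. Palladium-catalysed enolate arylation of 5 with an excess of 1 (Pd(OAc)2, rac-BINAP, Cs2CO3, dioxane, 80 °C) needs neither the iodonium salt nor enamine catalysis and gives the aldehyde as a mixture at C-2, (2RS,3R)-2-(4-bromofuran-3-yl)-3,7-dimethyloct-6-enal F1. The same methallylboration then gives 7 together with its epimer (4R,5S,6R)-5-(4-bromofuran-3-yl)-2,6,10-trimethylundeca-1,9-dien-4-ol F2, and the two diastereomers are separated by chromatography.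

**Further compounds**

F1 | step 3 | (2RS,3R)-2-(4-bromofuran-3-yl)-3,7-dimethyloct-6-enal | O=CC(c1cocc1Br)[C@H](C)CCC=C(C)C
F2 | step 3 | (4R,5S,6R)-5-(4-bromofuran-3-yl)-2,6,10-trimethylundeca-1,9-dien-4-ol | O[C@H](CC(C)=C)[C@H](c1cocc1Br)[C@H](C)CCC=C(C)C
F3 | step 6 | (4R,5R,6R)-5-[4-(1-hydroxybut-3-en-1-yl)furan-3-yl]-2,6,10-trimethylundeca-1,9-dien-4-ol | O[C@H](CC(C)=C)[C@@H](c1cocc1C(O)CC=C)[C@H](C)CCC=C(C)C
F4 | step 6 | (4S,6R,7R)-4-allyl-6-(2-methylallyl)-7-[(2R)-6-methylhept-5-en-2-yl]-6,7-dihydro-4H-furo[3,4-c]pyran | C=C(C)C[C@H]1O[C@@H](CC=C)c2cocc2[C@H]1[C@H](C)CCC=C(C)C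
F5 | step 6 | (4R,5R,7Z,10S)-5,10-epoxy-7-methyl-4-[(2R)-6-methylhept-5-en-2-yl]-5,6,9,10-tetrahydro-4H-cyclonona[c]furan | O1[C@@H]2C/C(C)=C\C[C@H]1c1cocc1[C@H]2[C@H](C)CCC=C(C)C
F6 | step 7 | (4R,5R,7Z)-7-methyl-4-[(2R)-6-methylhept-5-en-2-yl]-5,6,9,10-tetrahydro-4H-cyclonona[c]furan-5-yl acetate | CC(=O)O[C@@H]1C/C(C)=C\CCc2cocc2[C@H]1[C@H](C)CCC=C(C)C
F7 | step 7 | furan 1,3-endoperoxide of F6 | CC(=O)O[C@@H]1C/C(C)=C\CCC2=C(C3OOC2O3)[C@H]1[C@H](C)CCC=C(C)C
F8 | step 7 | (1R,3Z,7Z,9R)-7,8-diformyl-3-methyl-9-[(2R)-6-methylhept-5-en-2-yl]cyclonona-3,7-dien-1-yl acetate | CC(=O)O[C@@H]1C/C(C)=C\CC/C(C=O)=C(/C=O)[C@H]1[C@H](C)CCC=C(C)C
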